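**Assumption:** Leprolomin has no stereocentres, so there is no enantiomer to control. The two methyl ethers, the three free phenols and the regiochemical outcomes of the symmetry-based steps are taken as stated.

## Retrosynthesis
- The final disconnection is the diaryl ether C–O bond (Ullmann-type coupling), which splits the target into aryl bromide **8** (ring A) and phenol **17** (ring B), each carrying MOM-protected phenols.
- Both benzene rings are present from the start and come from resorcinol (**1**). Ring A is built by lithiation/methylation, Ir-catalysed C–H borylation, bromodeboronation, Friedel–Crafts acetylation, BCl3 demethylation and MOM protection.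
- Ring B is built from 3,5-bis(MOMO)anisole by lithiation/oxygenation between the two MOM groups, TBS protection, two directed lithiations to add Me then Ac, and desilylation.
- The two fragments are joined by the Cu-catalysed coupling, and a final acid step removes all three MOM groups.

## Route

**Step 1**
Reactants: 1 resorcinol
Product: 2 1,3-dimethoxybenzene
Conditions: MeI, K2CO3, acetone, reflux
Reagents that add atoms: MeI, CI
Why: Williamson O-methylation of both phenols.

**Step 2**
Reactants: 2
Product: 3 2,6-dimethoxytoluene (1,3-dimethoxy-2-methylbenzene)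
Conditions: n-BuLi, THF, 0 °C → rt; then MeI, –78 °C → rt
Reagents that add atoms: MeI, CI
Why: Directed ortho-metalation puts lithium at C2, between the two OMe groups, and MeI traps it.

**Step 3**
Reactants: 3
Product: 4 2-(3,5-dimethoxy-4-methylphenyl)-4,4,5,5-tetramethyl-1,3,2-dioxaborolane
Conditions: B2pin2, [Ir(OMe)(cod)]2 (1.5 mol%), dtbpy (3 mol%), THF, 80 °C
Reagents that add atoms: B2pin2, CC1(C)OB(OC1(C)C)B1OC(C)(C)C(C)(C)O1
Why: Ir-catalysed C–H borylation is sterically controlled and goes to C4, the only C–H not ortho to a substituent (meta to both OMe, para to Me). This is the position that becomes the ether carbon of ring A.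

**Step 4**
Reactants: 4
Product: 5 5-bromo-1,3-dimethoxy-2-methylbenzene
Conditions: CuBr2 (3 equiv), MeOH/H2O 1:1, 90 °C
Reagents that add atoms: CuBr2, Br[Cu]Br
Why: Cu(II)-mediated bromodeboronation of the aryl Bpin replaces boron with bromine at the same carbon.

**Step 5**
Reactants: 5
Product: 6 1-(2-bromo-4,6-dimethoxy-5-methylphenyl)ethan-1-one
Conditions: Ac2O, BF3·OEt2, DCE, 60 °C
Reagents that add atoms: Ac2O, CC(=O)OC(C)=O
Why: Friedel–Crafts acylation. The two remaining C–H positions are equivalent by symmetry and each is ortho to one OMe and para to the other, so only one regioisomer can form.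

**Step 6**
Reactants: 6
Product: 7 1-(2-bromo-6-hydroxy-4-methoxy-5-methylphenyl)ethan-1-one
Conditions: BCl3 (1.2 equiv), CH2Cl2, –78 → 0 °C; then aq. NaHCO3
Reagents that add atoms: none
Why: BCl3 chelates the acetyl C=O and cleaves only the ortho OMe. The para OMe survives and bromine blocks the other ortho position.

**Step 7**
Reactants: 7
Product: 8 1-[2-bromo-4-methoxy-6-(methoxymethoxy)-5-methylphenyl]ethan-1-one
Conditions: NaH, MOMCl, THF/DMF, 0 °C → rt
Reagents that add atoms: MOMCl, COCCl
Why: The chelated phenol is protected as its MOM ether, so it will not compete in the Cu-catalysed coupling.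

**Step 8**
Reactants: 1 resorcinol
Product: 9 1,3-bis(methoxymethoxy)benzene
Conditions: NaH (2.3 equiv), MOMCl (2.4 equiv), THF/DMF, 0 °C → rt
Reagents that add atoms: MOMCl, COCCl
Why: Double MOM protection gives a strong directing group and a protecting group that is removed by acid at the end.

**Step 9**
Reactants: 9
Product: 10 2-[3,5-bis(methoxymethoxy)phenyl]-4,4,5,5-tetramethyl-1,3,2-dioxaborolane
Conditions: B2pin2, [Ir(OMe)(cod)]2, dtbpy, THF, 80 °C
Reagents that add atoms: B2pin2, CC1(C)OB(OC1(C)C)B1OC(C)(C)C(C)(C)O1
Why: Sterically controlled Ir-catalysed C–H borylation occurs at C5, meta to both oxygens, and gives the 1,3,5-trioxygenated pattern.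

**Step 10**
Reactants: 10
Product: 11 3,5-bis(methoxymethoxy)phenol
Conditions: 30% H2O2, aq. NaOH, THF, 0 °C → rt
Reagents that add atoms: H2O2, OO
Why: Oxidative deborylation converts C–B to C–OH, and the MOM ethers are stable to base.

**Step 11**
Reactants: 11
Product: 12 1-methoxy-3,5-bis(methoxymethoxy)benzene
Conditions: MeI, K2CO3, acetone, 50 °C
Reagents that add atoms: MeI, CI
Why: O-methylation installs the OMe that is retained in ring B.

**Step 12**
Reactants: 12
Product: 13 2,6-bis(methoxymethoxy)-4-methoxyphenol
Conditions: n-BuLi, THF, –78 → –20 °C; B(OMe)3, –78 °C → rt; then 30% H2O2, aq. NaOH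
Reagents that add atoms: H2O2, OO (B(OMe)3 is lost as borate)
Why: Directed ortho-metalation occurs at C4 between the two strongly coordinating OMOM groups, which is more acidic than the positions next to OMe. Borylation then oxidation gives the phenol.

**Step 13**
Reactants: 13
Product: 14 tert-butyl[2,6-bis(methoxymethoxy)-4-methoxyphenoxy]dimethylsilane
Conditions: TBSCl, imidazole, DMF, rt
Reagents that add atoms: TBSCl, CC(C)(C)[Si](C)(C)Cl
Why: The phenol is masked as a silyl ether that survives organolithiums but can be removed with fluoride independently of the MOM groups.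

**Step 14**
Reactants: 14
Product: 15 tert-butyl[2,6-bis(methoxymethoxy)-4-methoxy-3-methylphenoxy]dimethylsilane
Conditions: n-BuLi, TMEDA, THF, –78 → –20 °C; then MeI
Reagents that add atoms: MeI, CI
Why: Directed metalation at C3, flanked by OMe and OMOM, then methylation. C3 and C5 are equivalent in 14, so no regiochemistry issue arises.

**Step 15**
Reactants: 15
Product: 16 1-[3-(tert-butyldimethylsilyloxy)-2,4-bis(methoxymethoxy)-6-methoxy-5-methylphenyl]ethan-1-one
Conditions: n-BuLi, TMEDA, THF, –78 → –20 °C; then N-methoxy-N-methylacetamide, –78 °C → rt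
Reagents that add atoms: CC(=O)N(C)OC
Why: Directed metalation at the only remaining C–H (C5), then acylation with a Weinreb amide stops cleanly at the ketone and puts the acetyl between OMe and OMOM.

**Step 16**
Reactants: 16
Product: 17 1-[3-hydroxy-2,4-bis(methoxymethoxy)-6-methoxy-5-methylphenyl]ethan-1-one
Conditions: TBAF, THF, 0 °C
Reagents that add atoms: none
Why: Fluoride removes only the silyl ether and leaves the MOM ethers and ketone intact.

**Step 17**
Reactants: 8 (aryl bromide) + 17 (phenol)
Product: 18 protected diaryl ether, 1-{2-[6-acetyl-… see SMILES in list]}, i.e. 8 and 17 joined through O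
Conditions: CuI (20 mol%), picolinic acid (40 mol%), K3PO4, DMSO, 90 °C
Reagents that add atoms: none
Why: Ullmann-type C–O coupling with a Cu/picolinate catalyst, which tolerates hindered 2,6-dialkoxyphenols. The bromide is activated by its ortho acetyl, and neither fragment contains a stereocentre.

**Step 18**
Reactants: 18
Product: 19 Leprolomin
Conditions: 3 M HCl, MeOH/THF 1:1, 50 °C
Reagents that add atoms: none
Why: Acidic hydrolysis of the three MOM acetals frees the three phenols. The diaryl ether, the two aryl methyl ethers and both acetyl groups are untouched. Each step carries a symmetric or fully substituted substrate through, so no stereochemistry is involved.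

## Compound list
1 | resorcinol | Oc1cccc(O)c1 | starting material
2 | 1,3-dimethoxybenzene | COc1cccc(OC)c1 | intermediate
3 | 2,6-dimethoxytoluene | COc1cccc(OC)c1C | intermediate
4 | 3,5-dimethoxy-4-methylphenyl-Bpin | COc1cc(B2OC(C)(C)C(C)(C)O2)cc(OC)c1C | intermediate
5 | 5-bromo-1,3-dimethoxy-2-methylbenzene | COc1cc(Br)cc(OC)c1C | intermediate
6 | 1-(2-bromo-4,6-dimethoxy-5-methylphenyl)ethan-1-one | CC(=O)c1c(Br)cc(OC)c(C)c1OC | intermediate
7 | 1-(2-bromo-6-hydroxy-4-methoxy-5-methylphenyl)ethan-1-one | CC(=O)c1c(Br)cc(OC)c(C)c1O | intermediate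
8 | 1-[2-bromo-4-methoxy-6-(methoxymethoxy)-5-methylphenyl]ethan-1-one | CC(=O)c1c(Br)cc(OC)c(C)c1OCOC | intermediate (ring A fragment)
9 | 1,3-bis(methoxymethoxy)benzene | COCOc1cccc(OCOC)c1 | intermediate
10 | 3,5-bis(methoxymethoxy)phenyl-Bpin | COCOc1cc(B2OC(C)(C)C(C)(C)O2)cc(OCOC)c1 | intermediate
11 | 3,5-bis(methoxymethoxy)phenol | COCOc1cc(O)cc(OCOC)c1 | intermediate
12 | 1-methoxy-3,5-bis(methoxymethoxy)benzene | COc1cc(OCOC)cc(OCOC)c1 | intermediate
13 | 2,6-bis(methoxymethoxy)-4-methoxyphenol | COc1cc(OCOC)c(O)c(OCOC)c1 | intermediate
14 | TBS ether of 13 | COc1cc(OCOC)c(O[Si](C)(C)C(C)(C)C)c(OCOC)c1 | intermediate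
15 | 3-methyl derivative of 14 | COc1c(C)c(OCOC)c(O[Si](C)(C)C(C)(C)C)c(OCOC)c1 | intermediate
16 | 3-acetyl derivative of 15 (acetophenone) | COc1c(C)c(OCOC)c(O[Si](C)(C)C(C)(C)C)c(OCOC)c1C(C)=O | intermediate
17 | 1-[3-hydroxy-2,4-bis(methoxymethoxy)-6-methoxy-5-methylphenyl]ethan-1-one | COc1c(C)c(OCOC)c(O)c(OCOC)c1C(C)=O | intermediate (ring B fragment)
18 | tris-MOM diaryl ether | CC(=O)c1c(Oc2c(OCOC)c(C)c(OC)c(C(C)=O)c2OCOC)cc(OC)c(C)c1OCOC | intermediate
19 | Leprolomin (achiral) | COc1cc(Oc2c(O)c(C)c(OC)c(C(C)=O)c2O)c(C(C)=O)c(O)c1C | target

**Total steps:** 18.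
**Longest linear sequence:** 11 (steps 8–16, then 17 and 18), which is 61% of the total.

## Three steps most likely to fail
1. **Step 17, hindered Ullmann C–O coupling.** The phenol has two ortho OMOM groups and the ring is fully substituted.
   Fallback: change the bond-forming mechanism to SNAr. Make the 2-fluoroacetophenone analogue of 8 by Cu-mediated fluorodeboronation of 4 followed by steps 5–7, then couple it with the phenoxide of 17 in DMSO with Cs2CO3.
2. **Step 12, regioselective metalation and oxygenation between the two OMOM groups.** It may be less selective than expected or give over-metalation.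
   Fallback: change the oxygenation strategy. Use Elbs persulfate para-hydroxylation of 3,5-bis(benzyloxy)phenol, then selectively methylate the less hindered hydroquinone OH. Carry Bn in place of MOM through the ring B sequence and remove it by hydrogenolysis at the end.
3. **Step 4, CuBr2 bromodeboronation of a very electron-rich arylboronate.** Ring bromination or protodeboronation may compete.
   Fallback: oxidise 4 to 3,5-dimethoxy-4-methylphenol, then acetylate to the phenolic ketone with BF3/AcOH, convert it to the aryl triflate, and use Pd-catalysed C–O coupling (tBuBrettPhos) with 17. This replaces the aryl bromide/Cu coupling with a triflate/Pd coupling.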